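**Plan**

- Retrosynthesis: cut the aryl–CH2 bond at C8 (sp2–sp3 Negishi coupling), then the C4–C4a bond of ring C, then the O1–C2 ether bond. This leaves three pieces: a phloroglucinol-derived iodophenol (ring A), an allylated 2,4-diacetoxybenzaldehyde (ring B with C2–C4), and a hydrated lavandulyl iodide.
- Forward: the ring-A phenol is iodinated ortho to OH and joined through O1 to the ring-B carbinol; the alkene is cut to the C4 aldehyde; a polarity-reversed aryl-metal closure C4a→C4 builds ring C; oxidation gives the flavanone; C8 is iodinated, the side chain is coupled, and the protecting groups are removed.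
- Enabling feature: C4a is the ring-A carbon between O1 and O5. In the symmetric 3,5-bis(silyloxy)phenol it is the carbon ortho to the free OH, so one iodination marks it, and the C–I bond then lies six atoms from the aldehyde carbon (C4a–C8a–O1–C2–C3–C4). C6 sits between the two silyl ethers at O5 and O7 and is blocked, so after closure only C8 is open for the side chain.
- Stereochemistry: C2 (S) comes from a Brown allylboration ((R)-carbinol) followed by Mitsunobu inversion. The side-chain (R) centre comes from an Evans dienolate alkylation with the (S)-4-benzyl auxiliary. The C4 carbinol formed in the closure is oxidised away.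
- Protecting groups: acetates on ring B keep the benzylic C2 from ionising; TIPS on ring A also steers both iodinations; the closure is run without acid or base so that C2 and the C5 silyl ether survive.

Key step: step 7

Remark: the facial sense of the allylborane in step 4 is taken from the benzaldehyde precedent, in which the reagent of the (+)-α-pinene series gives the (S)-carbinol; the (−)-α-pinene series is therefore used.

**Step 1**
Reactants: 1 phloroglucinol
Product: 2 3,5-bis(triisopropylsilyloxy)phenol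
Conditions: i-Pr3SiCl (2.0 equiv), imidazole, DMF, 0 °C to rt; chromatographic separation from mono- and tris-ethers
Reagents that add atoms: chlorotriisopropylsilane, CC(C)[Si](Cl)(C(C)C)C(C)C
Why: Statistical imidazole-mediated O-silylation of the symmetric triol with two equivalents of the bulky chlorosilane should give the bis-ether as the main fraction, and the mono- and tris-ethers can be recycled.

**Step 2**
Reactants: 2 3,5-bis(triisopropylsilyloxy)phenol
Product: 3 2-iodo-3,5-bis(triisopropylsilyloxy)phenol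
Conditions: NIS (1.0 equiv), CH2Cl2, −40 to 0 °C
Reagents that add atoms: N-iodosuccinimide, O=C1CCC(=O)N1I
Why: Electrophilic aromatic iodination should occur at one of the two equivalent carbons ortho to the free hydroxyl, because the only other open carbon lies between two OTIPS groups and is shielded.

**Step 3**
Reactants: 4 2,4-dihydroxybenzaldehyde
Product: 5 2,4-diacetoxybenzaldehyde
Conditions: Ac2O, pyridine, DMAP (cat.), 0 °C to rt
Reagents that add atoms: acetic anhydride, CC(=O)OC(C)=O
Why: DMAP-catalysed acylation converts both phenols into acetates, which withdraw electron density from ring B so that the benzylic carbon next to it can later be substituted with clean inversion.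

**Step 4**
Reactants: 5 2,4-diacetoxybenzaldehyde
Product: 7 (R)-4-(1-hydroxybut-3-en-1-yl)-1,3-phenylene diacetate, via borinate ester 6 (not isolated)
Conditions: (+)-Ipc2B(allyl) [(−)-α-pinene series], Et2O, −78 °C; then H2O2, pH 7 phosphate buffer, MeOH, 0 °C to rt
Reagents that add atoms: B-allyldiisopinocampheylborane of the (−)-α-pinene series, C=CCB([C@H]1C[C@H]2C[C@@H]([C@@H]1C)C2(C)C)[C@H]1C[C@H]2C[C@@H]([C@@H]1C)C2(C)C
Why: Brown asymmetric allylboration through a closed chair transition state, in which the isopinocampheyl groups shield one face of the aldehyde, should set the (R)-carbinol centre, and the buffered oxidative work-up avoids base-induced migration of the ortho acetyl group.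

**Step 5**
Reactants: 3 2-iodo-3,5-bis(triisopropylsilyloxy)phenol; 7 (R)-4-(1-hydroxybut-3-en-1-yl)-1,3-phenylene diacetate
Product: 8 (S)-4-{1-[2-iodo-3,5-bis(triisopropylsilyloxy)phenoxy]but-3-en-1-yl}-1,3-phenylene diacetate
Conditions: PPh3, DIAD, toluene, 0 °C to rt
Reagents that add atoms: none
Why: Mitsunobu etherification, an SN2 displacement of the alkoxyphosphonium ion by the acidic iodophenol, should invert the carbinol centre to the (S)-aryl ether (the future C2), because the acetoxy groups keep the benzylic carbon from ionising.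

**Step 6**
Reactants: 8 (S)-4-{1-[2-iodo-3,5-bis(triisopropylsilyloxy)phenoxy]but-3-en-1-yl}-1,3-phenylene diacetate
Product: 10 (S)-4-{1-[2-iodo-3,5-bis(triisopropylsilyloxy)phenoxy]-3-oxopropyl}-1,3-phenylene diacetate, via vicinal diol 9 (not isolated)
Conditions: OsO4 (2 mol %), NaIO4, 2,6-lutidine, dioxane–H2O (3:1), rt; used directly
Reagents that add atoms: osmium tetroxide, O=[Os](=O)(=O)=O; sodium periodate NaIO4 (terminal oxygen source), [Na+].[O-]I(=O)(=O)=O
Why: Lemieux–Johnson cleavage (OsO4-catalysed dihydroxylation, then periodate scission, buffered by 2,6-lutidine) shortens the terminal alkene to the aldehyde that becomes C4 without touching the aryl iodide or the stereocentre.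

**Step 7**
Reactants: 10 (S)-4-{1-[2-iodo-3,5-bis(triisopropylsilyloxy)phenoxy]-3-oxopropyl}-1,3-phenylene diacetate
Product: 12 4-[(2S,4RS)-4-hydroxy-5,7-bis(triisopropylsilyloxy)chroman-2-yl]-1,3-phenylene diacetate, via arylchromium dichloride 11 (not isolated)
Conditions: CrCl2 (6 equiv), NiCl2 (5 mol %), degassed DMF–DMSO, rt; pH 7 buffer work-up
Reagents that add atoms: none
Why: Zerovalent nickel (formed from NiCl2 and CrCl2) inserts into the C4a–I bond and transmetalates to trivalent chromium, so that C4a, electrophilic in the iodide, becomes a nucleophilic arylchromium dichloride that adds to the aldehyde carbon C4, itself an electrophile (Nozaki–Hiyama–Kishi reaction; closest precedent: intramolecular aryl iodide–aldehyde NHK cyclisations). Ring C closes in the 6-exo-trig mode through C4a–C8a–O1–C2–C3–C4. The new stereocentre C4 is not controlled, and both epimers are oxidised to the same ketone in step 8. The step needs chemoselectivity for the C–I bond over the two aryl acetates, the silyl ethers and the base-sensitive β-aryloxy aldehyde; organochromium reagents add only to the aldehyde, and the neutral aprotic medium gives no E1cB loss of the ring-A phenoxide, so C2 should stay (S). Regioselectivity is built in, since the iodine marks the one ortho carbon that becomes C4a and leaves the other ortho carbon as C8 for the side chain.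

**Step 8**
Reactants: 12 4-[(2S,4RS)-4-hydroxy-5,7-bis(triisopropylsilyloxy)chroman-2-yl]-1,3-phenylene diacetate
Product: 13 (S)-4-[4-oxo-5,7-bis(triisopropylsilyloxy)chroman-2-yl]-1,3-phenylene diacetate
Conditions: Dess–Martin periodinane, pyridine, CH2Cl2, 0 °C to rt
Reagents that add atoms: none
Why: Dess–Martin oxidation of the benzylic alcohol gives the aryl ketone and removes the uncontrolled C4 centre, so both C4 epimers converge on one flavanone while the buffered medium leaves C2 untouched.

**Step 9**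
Reactants: 13 (S)-4-[4-oxo-5,7-bis(triisopropylsilyloxy)chroman-2-yl]-1,3-phenylene diacetate
Product: 14 (S)-4-[8-iodo-4-oxo-5,7-bis(triisopropylsilyloxy)chroman-2-yl]-1,3-phenylene diacetate
Conditions: NIS (1.1 equiv), CF3CO2H (10 mol %), MeCN, 0 °C to rt
Reagents that add atoms: N-iodosuccinimide, O=C1CCC(=O)N1I
Why: Electrophilic aromatic iodination of ring A should go to C8, between O1 and the C7 silyl ether, because C6 is flanked by two OTIPS groups and the acetylated ring B is deactivated, in line with the known C8 halogenation of 5,7-di-O-protected flavonoids.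

**Step 10**
Reactants: 15 (S)-4-benzyloxazolidin-2-one; 16 3-methylbut-2-enoyl chloride
Product: 18 (S)-4-benzyl-3-(3-methylbut-2-enoyl)oxazolidin-2-one, via lithium oxazolidinide 17 (not isolated)
Conditions: n-BuLi, THF, −78 °C; then 16, −78 to 0 °C
Reagents that add atoms: none
Why: N-acylation of the lithiated Evans oxazolidinone with the acid chloride installs the chiral auxiliary without amine base, which would isomerise the acid chloride through a vinylketene.

**Step 11**
Reactants: 18 (S)-4-benzyl-3-(3-methylbut-2-enoyl)oxazolidin-2-one; 19 1-bromo-3-methylbut-2-ene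
Product: 21 (S)-4-benzyl-3-[(S)-5-methyl-2-(prop-1-en-2-yl)hex-4-enoyl]oxazolidin-2-one, via sodium dienolate 20 (not isolated)
Conditions: NaN(SiMe3)2, THF, −78 °C; then 19, −78 to −40 °C
Reagents that add atoms: none
Why: Evans asymmetric alkylation: γ-deprotonation gives the chelated (Z)-dienolate, which is alkylated at the α-carbon on the face opposite the benzyl group with shift of the double bond into the isopropenyl position, setting the (S)-centre that becomes the side-chain stereocentre.

**Step 12**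
Reactants: 21 (S)-4-benzyl-3-[(S)-5-methyl-2-(prop-1-en-2-yl)hex-4-enoyl]oxazolidin-2-one
Product: 22 (S)-4-benzyl-3-{(2S)-2-[(3,3-dimethyloxiran-2-yl)methyl]-3-methylbut-3-enoyl}oxazolidin-2-one (both epimers at the oxirane CH)
Conditions: mCPBA (1.0 equiv), CH2Cl2, −20 to 0 °C
Reagents that add atoms: 3-chloroperoxybenzoic acid, OOC(=O)c1cccc(Cl)c1
Why: Prilezhaev epoxidation with one equivalent of peracid should select the more electron-rich trisubstituted alkene over the 1,1-disubstituted isopropenyl group (as in limonene), and the new oxirane centre is removed in the next step.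

**Step 13**
Reactants: 22 (S)-4-benzyl-3-{(2S)-2-[(3,3-dimethyloxiran-2-yl)methyl]-3-methylbut-3-enoyl}oxazolidin-2-one
Product: 23 (S)-5-methyl-2-(prop-1-en-2-yl)hexane-1,5-diol
Conditions: LiAlH4, THF, 0 °C to rt
Reagents that add atoms: none
Why: Hydride reduction removes the auxiliary reductively to the primary alcohol and opens the trisubstituted epoxide at its less hindered CH carbon, which gives the tertiary alcohol and leaves the stereocentre untouched.

**Step 14**
Reactants: 23 (S)-5-methyl-2-(prop-1-en-2-yl)hexane-1,5-diol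
Product: 24 (S)-6-iodo-2-methyl-5-(prop-1-en-2-yl)hexan-2-ol
Conditions: I2, PPh3, imidazole, CH2Cl2, 0 °C
Reagents that add atoms: iodine, II
Why: Appel-type iodination (Garegg–Samuelsson conditions) should convert only the primary alcohol, since the tertiary one is too hindered to form the alkoxyphosphonium ion.

**Step 15**
Reactants: 24 (S)-6-iodo-2-methyl-5-(prop-1-en-2-yl)hexan-2-ol
Product: 25 (S)-triethyl{[6-iodo-2-methyl-5-(prop-1-en-2-yl)hexan-2-yl]oxy}silane
Conditions: Et3SiOTf, 2,6-lutidine, CH2Cl2, −78 to 0 °C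
Reagents that add atoms: triethylsilyl trifluoromethanesulfonate, CC[Si](CC)(CC)OS(=O)(=O)C(F)(F)F
Why: Silylation of the tertiary alcohol with the silyl triflate masks the acidic proton before the organozinc reagent is made.

**Step 16**
Reactants: 14 (S)-4-[8-iodo-4-oxo-5,7-bis(triisopropylsilyloxy)chroman-2-yl]-1,3-phenylene diacetate; 25 (S)-triethyl{[6-iodo-2-methyl-5-(prop-1-en-2-yl)hexan-2-yl]oxy}silane
Product: 27 4-[(2S)-8-[(2R)-5-methyl-2-(prop-1-en-2-yl)-5-(triethylsilyloxy)hexyl]-4-oxo-5,7-bis(triisopropylsilyloxy)chroman-2-yl]-1,3-phenylene diacetate, via alkylzinc iodide 26 (not isolated)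
Conditions: 25, Zn dust (activated with 1,2-dibromoethane and Me3SiCl), DMA, 40 °C; then 14, Pd(OAc)2 (5 mol %), SPhos (10 mol %), THF, rt to 40 °C
Reagents that add atoms: none
Why: Negishi cross-coupling of the primary alkylzinc iodide at C8 with a biarylphosphine ligand suited to di-ortho-substituted aryl iodides should join the side chain under neutral conditions that neither open the flavanone ring nor involve the side-chain stereocentre.

**Step 17**
Reactants: 27 4-[(2S)-8-[(2R)-5-methyl-2-(prop-1-en-2-yl)-5-(triethylsilyloxy)hexyl]-4-oxo-5,7-bis(triisopropylsilyloxy)chroman-2-yl]-1,3-phenylene diacetate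
Product: 28 4-[(2S)-5,7-dihydroxy-8-[(2R)-5-hydroxy-5-methyl-2-(prop-1-en-2-yl)hexyl]-4-oxochroman-2-yl]-1,3-phenylene diacetate
Conditions: Bu4NF, AcOH (1:1), THF, 0 °C to rt
Reagents that add atoms: none
Why: Buffered fluoride desilylation cleaves the two aryl TIPS ethers and the TES ether, while the acetic acid suppresses phenoxide formation and with it retro-oxa-Michael opening at C2 and acid-free conditions spare the isopropenyl group.

**Step 18**
Reactants: 28 4-[(2S)-5,7-dihydroxy-8-[(2R)-5-hydroxy-5-methyl-2-(prop-1-en-2-yl)hexyl]-4-oxochroman-2-yl]-1,3-phenylene diacetate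
Product: 29 norkurarinol
Conditions: NH4OAc, MeOH–H2O (4:1), rt
Reagents that add atoms: none
Why: Neutral ammonium acetate-mediated methanolysis (transesterification) of the two aryl acetates should free the ring-B phenols without base, so that C2 (S) is not epimerised through ring opening to the chalcone.

**Compound list**

1 | phloroglucinol (benzene-1,3,5-triol) | Oc1cc(O)cc(O)c1 | starting material
2 | 3,5-bis(triisopropylsilyloxy)phenol | Oc1cc(O[Si](C(C)C)(C(C)C)C(C)C)cc(O[Si](C(C)C)(C(C)C)C(C)C)c1 | intermediate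
3 | 2-iodo-3,5-bis(triisopropylsilyloxy)phenol | Oc1cc(O[Si](C(C)C)(C(C)C)C(C)C)cc(O[Si](C(C)C)(C(C)C)C(C)C)c1I | intermediate
4 | 2,4-dihydroxybenzaldehyde | O=Cc1ccc(O)cc1O | starting material
5 | 2,4-diacetoxybenzaldehyde (4-formyl-1,3-phenylene diacetate) | CC(=O)Oc1ccc(C=O)c(OC(C)=O)c1 | intermediate
6 | O-diisopinocampheylboryl derivative of 7 (borinate ester, (−)-α-pinene series) | CC(=O)Oc1ccc([C@H](OB([C@H]2C[C@H]3C[C@@H]([C@@H]2C)C3(C)C)[C@H]2C[C@H]3C[C@@H]([C@@H]2C)C3(C)C)CC=C)c(OC(C)=O)c1 | intermediate (not isolated)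
7 | (R)-4-(1-hydroxybut-3-en-1-yl)-1,3-phenylene diacetate | CC(=O)Oc1ccc([C@H](O)CC=C)c(OC(C)=O)c1 | intermediate
8 | (S)-4-{1-[2-iodo-3,5-bis(triisopropylsilyloxy)phenoxy]but-3-en-1-yl}-1,3-phenylene diacetate | C=CC[C@H](Oc1cc(O[Si](C(C)C)(C(C)C)C(C)C)cc(O[Si](C(C)C)(C(C)C)C(C)C)c1I)c1ccc(OC(C)=O)cc1OC(C)=O | intermediate
9 | 4-{(1S)-3,4-dihydroxy-1-[2-iodo-3,5-bis(triisopropylsilyloxy)phenoxy]butyl}-1,3-phenylene diacetate (both C3 epimers) | OCC(O)C[C@H](Oc1cc(O[Si](C(C)C)(C(C)C)C(C)C)cc(O[Si](C(C)C)(C(C)C)C(C)C)c1I)c1ccc(OC(C)=O)cc1OC(C)=O | intermediate (not isolated)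
10 | (S)-4-{1-[2-iodo-3,5-bis(triisopropylsilyloxy)phenoxy]-3-oxopropyl}-1,3-phenylene diacetate | O=CC[C@H](Oc1cc(O[Si](C(C)C)(C(C)C)C(C)C)cc(O[Si](C(C)C)(C(C)C)C(C)C)c1I)c1ccc(OC(C)=O)cc1OC(C)=O | intermediate
11 | arylchromium dichloride in which CrCl2 (trivalent chromium) replaces the iodine of 10 | O=CC[C@H](Oc1cc(O[Si](C(C)C)(C(C)C)C(C)C)cc(O[Si](C(C)C)(C(C)C)C(C)C)c1[Cr](Cl)Cl)c1ccc(OC(C)=O)cc1OC(C)=O | intermediate (not isolated)
12 | 4-[(2S,4RS)-4-hydroxy-5,7-bis(triisopropylsilyloxy)chroman-2-yl]-1,3-phenylene diacetate | CC(=O)Oc1ccc([C@@H]2CC(O)c3c(O[Si](C(C)C)(C(C)C)C(C)C)cc(O[Si](C(C)C)(C(C)C)C(C)C)cc3O2)c(OC(C)=O)c1 | intermediate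
13 | (S)-4-[4-oxo-5,7-bis(triisopropylsilyloxy)chroman-2-yl]-1,3-phenylene diacetate | CC(=O)Oc1ccc([C@@H]2CC(=O)c3c(O[Si](C(C)C)(C(C)C)C(C)C)cc(O[Si](C(C)C)(C(C)C)C(C)C)cc3O2)c(OC(C)=O)c1 | intermediate
14 | (S)-4-[8-iodo-4-oxo-5,7-bis(triisopropylsilyloxy)chroman-2-yl]-1,3-phenylene diacetate | CC(=O)Oc1ccc([C@@H]2CC(=O)c3c(O[Si](C(C)C)(C(C)C)C(C)C)cc(O[Si](C(C)C)(C(C)C)C(C)C)c(I)c3O2)c(OC(C)=O)c1 | intermediate
15 | (S)-4-benzyloxazolidin-2-one | O=C1N[C@@H](Cc2ccccc2)CO1 | starting material
16 | 3-methylbut-2-enoyl chloride | CC(C)=CC(Cl)=O | starting material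
17 | lithium salt of 15 (N-lithio oxazolidinone) | [Li+].O=C1[N-][C@@H](Cc2ccccc2)CO1 | intermediate (not isolated)
18 | (S)-4-benzyl-3-(3-methylbut-2-enoyl)oxazolidin-2-one | CC(C)=CC(=O)N1[C@@H](Cc2ccccc2)COC1=O | intermediate
19 | 1-bromo-3-methylbut-2-ene (prenyl bromide) | CC(C)=CCBr | starting material
20 | sodium (Z)-dienolate of 18 | [Na+].C=C(C)/C=C(\[O-])N1[C@@H](Cc2ccccc2)COC1=O | intermediate (not isolated)
21 | (S)-4-benzyl-3-[(S)-5-methyl-2-(prop-1-en-2-yl)hex-4-enoyl]oxazolidin-2-one | C=C(C)[C@H](CC=C(C)C)C(=O)N1[C@@H](Cc2ccccc2)COC1=O | intermediate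
22 | (S)-4-benzyl-3-{(2S)-2-[(3,3-dimethyloxiran-2-yl)methyl]-3-methylbut-3-enoyl}oxazolidin-2-one (both oxirane epimers) | C=C(C)[C@H](CC1OC1(C)C)C(=O)N1[C@@H](Cc2ccccc2)COC1=O | intermediate
23 | (S)-5-methyl-2-(prop-1-en-2-yl)hexane-1,5-diol | C=C(C)[C@H](CCC(C)(C)O)CO | intermediate
24 | (S)-6-iodo-2-methyl-5-(prop-1-en-2-yl)hexan-2-ol | C=C(C)[C@H](CCC(C)(C)O)CI | intermediate
25 | (S)-triethyl{[6-iodo-2-methyl-5-(prop-1-en-2-yl)hexan-2-yl]oxy}silane | C=C(C)[C@H](CCC(C)(C)O[Si](CC)(CC)CC)CI | intermediate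
26 | alkylzinc iodide from 25 (Zn inserted into the C–I bond) | C=C(C)[C@H](CCC(C)(C)O[Si](CC)(CC)CC)C[Zn]I | intermediate (not isolated)
27 | 4-[(2S)-8-[(2R)-5-methyl-2-(prop-1-en-2-yl)-5-(triethylsilyloxy)hexyl]-4-oxo-5,7-bis(triisopropylsilyloxy)chroman-2-yl]-1,3-phenylene diacetate | C=C(C)[C@H](CCC(C)(C)O[Si](CC)(CC)CC)Cc1c(O[Si](C(C)C)(C(C)C)C(C)C)cc(O[Si](C(C)C)(C(C)C)C(C)C)c2c1O[C@H](c1ccc(OC(C)=O)cc1OC(C)=O)CC2=O | intermediate
28 | 4-[(2S)-5,7-dihydroxy-8-[(2R)-5-hydroxy-5-methyl-2-(prop-1-en-2-yl)hexyl]-4-oxochroman-2-yl]-1,3-phenylene diacetate | C=C(C)[C@H](CCC(C)(C)O)Cc1c(O)cc(O)c2c1O[C@H](c1ccc(OC(C)=O)cc1OC(C)=O)CC2=O | intermediate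
29 | norkurarinol, (2S)-2-(2,4-dihydroxyphenyl)-5,7-dihydroxy-8-[(2R)-5-hydroxy-5-methyl-2-(prop-1-en-2-yl)hexyl]chroman-4-one | C=C(C)[C@H](CCC(C)(C)O)Cc1c(O)cc(O)c2c1O[C@H](c1ccc(O)cc1O)CC2=O | target

**Step count and risks**

Total steps: 18. Longest linear sequence: 10 steps (steps 1, 2, 5–9, 16–18; equally steps 3, 4, 5–9, 16–18).

Steps most likely to fail:

1. Step 7. Insertion into the C4a–I bond, which is flanked by the ether oxygen and the C5 OTIPS group, may be slow, and the arylchromium species may be protonated before it reaches the aldehyde, so iodine is lost without ring closure. The fallback closes the same bond in the natural polarity, by Friedel–Crafts acylation of the iodine-free ring. It sets out from 2 and 7. Mitsunobu coupling (PPh3, DIAD) gives (S)-4-{1-[3,5-bis(triisopropylsilyloxy)phenoxy]but-3-en-1-yl}-1,3-phenylene diacetate F1. OsO4/NaIO4 cleavage through the vicinal diol F2 gives the aldehyde F3, and Pinnick oxidation (NaClO2, NaH2PO4, 2-methylbut-2-ene) gives the β-aryloxy acid F4. 1-Chloro-N,N,2-trimethylprop-1-en-1-amine converts it into the acid chloride F5, and SnCl4 (CH2Cl2, −78 °C) closes ring C at either of the two equivalent ortho carbons. The fallback comes back to the route at 13.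

2. Step 5. The activated benzylic oxygen may leave by elimination toward the conjugated aryl diene, or by partial ionisation that erodes the configuration of C2; the ortho acetyl group may also migrate to the carbinol before activation. The fallback forms the O1–C2 bond under catalyst control without a benzylic alcohol. It sets out from 5 and 3. Wittig reaction with (triphenylphosphoranylidene)acetaldehyde gives (E)-3-(2,4-diacetoxyphenyl)acrylaldehyde F6; Luche reduction (NaBH4, CeCl3, MeOH, −20 °C) gives the cinnamyl alcohol F7; ClCO2Me and pyridine give the methyl carbonate F8. Iridium-catalysed asymmetric allylic etherification ([Ir(cod)Cl]2, chiral phosphoramidite of the series that gives the (S)-ether, THF) with the lithium phenoxide F9 (from 3 and LiN(SiMe3)2) gives the branched (S)-allyl aryl ether F10. Hydroboration with 9-BBN to the alkylborane F11 and oxidation with NaBO3 give the primary alcohol F12, and Dess–Martin oxidation comes back to the route at 10.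

3. Step 16. Oxidative addition and transmetalation at the C8 iodide, flanked by O1 and the C7 OTIPS group, may be slow, so that protodezincation or β-hydride elimination of the alkyl partner wins. The fallback is a B-alkyl Suzuki–Miyaura coupling. It sets out from 25. Iodine–lithium exchange (t-BuLi, Et2O, −78 °C) gives the alkyllithium F13, and B-methoxy-9-BBN converts it into the lithium borinate complex F14. Coupling with 14 (Pd(dppf)Cl2, AsPh3, K3PO4, DMF–H2O, rt) comes back to the route at 27.

**Further compounds**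

F1 | step 7 | (S)-4-{1-[3,5-bis(triisopropylsilyloxy)phenoxy]but-3-en-1-yl}-1,3-phenylene diacetate | C=CC[C@H](Oc1cc(O[Si](C(C)C)(C(C)C)C(C)C)cc(O[Si](C(C)C)(C(C)C)C(C)C)c1)c1ccc(OC(C)=O)cc1OC(C)=O
F2 | step 7 | 4-{(1S)-1-[3,5-bis(triisopropylsilyloxy)phenoxy]-3,4-dihydroxybutyl}-1,3-phenylene diacetate (both C3 epimers) | OCC(O)C[C@H](Oc1cc(O[Si](C(C)C)(C(C)C)C(C)C)cc(O[Si](C(C)C)(C(C)C)C(C)C)c1)c1ccc(OC(C)=O)cc1OC(C)=O
F3 | step 7 | (S)-4-{1-[3,5-bis(triisopropylsilyloxy)phenoxy]-3-oxopropyl}-1,3-phenylene diacetate | O=CC[C@H](Oc1cc(O[Si](C(C)C)(C(C)C)C(C)C)cc(O[Si](C(C)C)(C(C)C)C(C)C)c1)c1ccc(OC(C)=O)cc1OC(C)=O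
F4 | step 7 | (S)-3-[3,5-bis(triisopropylsilyloxy)phenoxy]-3-(2,4-diacetoxyphenyl)propanoic acid | OC(=O)C[C@H](Oc1cc(O[Si](C(C)C)(C(C)C)C(C)C)cc(O[Si](C(C)C)(C(C)C)C(C)C)c1)c1ccc(OC(C)=O)cc1OC(C)=O
F5 | step 7 | (S)-3-[3,5-bis(triisopropylsilyloxy)phenoxy]-3-(2,4-diacetoxyphenyl)propanoyl chloride | ClC(=O)C[C@H](Oc1cc(O[Si](C(C)C)(C(C)C)C(C)C)cc(O[Si](C(C)C)(C(C)C)C(C)C)c1)c1ccc(OC(C)=O)cc1OC(C)=O
F6 | step 5 | (E)-3-(2,4-diacetoxyphenyl)acrylaldehyde | O=C/C=C/c1ccc(OC(C)=O)cc1OC(C)=O
F7 | step 5 | (E)-4-(3-hydroxyprop-1-en-1-yl)-1,3-phenylene diacetate | OC/C=C/c1ccc(OC(C)=O)cc1OC(C)=O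
F8 | step 5 | (E)-3-(2,4-diacetoxyphenyl)allyl methyl carbonate | COC(=O)OC/C=C/c1ccc(OC(C)=O)cc1OC(C)=O
F9 | step 5 | lithium 2-iodo-3,5-bis(triisopropylsilyloxy)phenoxide | [Li+].[O-]c1cc(O[Si](C(C)C)(C(C)C)C(C)C)cc(O[Si](C(C)C)(C(C)C)C(C)C)c1I
F10 | step 5 | (S)-4-{1-[2-iodo-3,5-bis(triisopropylsilyloxy)phenoxy]prop-2-en-1-yl}-1,3-phenylene diacetate | C=C[C@H](Oc1cc(O[Si](C(C)C)(C(C)C)C(C)C)cc(O[Si](C(C)C)(C(C)C)C(C)C)c1I)c1ccc(OC(C)=O)cc1OC(C)=O
F11 | step 5 | B-alkyl-9-borabicyclo[3.3.1]nonane from terminal hydroboration of F10 | C(C[C@H](Oc1cc(O[Si](C(C)C)(C(C)C)C(C)C)cc(O[Si](C(C)C)(C(C)C)C(C)C)c1I)c1ccc(OC(C)=O)cc1OC(C)=O)B1C2CCCC1CCC2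
F12 | step 5 | (S)-4-{3-hydroxy-1-[2-iodo-3,5-bis(triisopropylsilyloxy)phenoxy]propyl}-1,3-phenylene diacetate | OCC[C@H](Oc1cc(O[Si](C(C)C)(C(C)C)C(C)C)cc(O[Si](C(C)C)(C(C)C)C(C)C)c1I)c1ccc(OC(C)=O)cc1OC(C)=O
F13 | step 16 | alkyllithium from 25 (lithium in place of iodine) | C=C(C)[C@H](CCC(C)(C)O[Si](CC)(CC)CC)C[Li]
F14 | step 16 | lithium B-alkyl-B-methoxy-9-borabicyclo[3.3.1]nonane borinate complex from F13 | [Li+].C=C(C)[C@H](CCC(C)(C)O[Si](CC)(CC)CC)C[B-]1(OC)C2CCCC1CCC2
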